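The route rests on opening ring C of the flavanone at three bonds. C4 is a ketone carbon wedged between C4a of ring A and the C3–C2 pair that carries the phenyl group, and O1 sits on the neighbouring C8a, so C4 can be delivered as carbon monoxide. One palladium-catalysed operation joins a hexasubstituted 2-iodophenol, CO and phenylacetylene, makes C4a–C4, C4–C3 and O1–C2, and closes ring C as a flavone. The iodophenol already carries the MOM-protected pyranone at C6, the prenyl group at C8 and MOM ethers on O5 and O7, so O1 is its only free phenol. Asymmetric copper hydride reduction then sets C2 and acid releases the three hydroxy groups.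

Key step: step 13

Assumption: the target SMILES defines no axial chirality, so the hindered pyranone–ring A axis is treated as stereochemically undefined, and rotamers or atropisomers of the MOM-protected intermediates are carried on together and converge on the target.

Step 1
Reactants: 1 3-pentanone
Product: 2 (Z)-3-(trimethylsilyloxy)pent-2-ene
Conditions: TMSOTf, Et3N, CH2Cl2, 0 °C
Reagents that add atoms: trimethylsilyl triflate, C[Si](C)(C)OS(=O)(=O)C(F)(F)F
Why: Soft enolisation and O-silylation (silyl enol ether formation) of a symmetrical ketone can give only one regioisomer, and the olefin geometry disappears in the next step.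

Step 2
Reactants: 2 (Z)-3-(trimethylsilyloxy)pent-2-ene; 3 malonyl dichloride
Product: 4 6-ethyl-4-hydroxy-5-methyl-2H-pyran-2-one
Conditions: Et2O, −78 °C to rt
Reagents that add atoms: none
Why: In this Effenberger-type pyranone synthesis one acid chloride C-acylates the silyl enol ether and the enol oxygen of the resulting tricarbonyl chain lactonises on the second, which puts ethyl on C6 and methyl on C5 of the pyranone.

Step 3
Reactants: 4 6-ethyl-4-hydroxy-5-methyl-2H-pyran-2-one
Product: 5 6-ethyl-4-hydroxy-3-iodo-5-methyl-2H-pyran-2-one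
Conditions: NIS, MeCN, 0 °C to rt, dark
Reagents that add atoms: N-iodosuccinimide, O=C1CCC(=O)N1I
Why: Electrophilic iodination of the enolic beta-dicarbonyl unit must occur at C3, the only unsubstituted ring carbon.

Step 4
Reactants: 5 6-ethyl-4-hydroxy-3-iodo-5-methyl-2H-pyran-2-one
Product: 6 6-ethyl-3-iodo-4-(methoxymethoxy)-5-methyl-2H-pyran-2-one
Conditions: MOMCl, i-Pr2NEt, CH2Cl2, 0 °C to rt
Reagents that add atoms: chloromethyl methyl ether, COCCl
Why: O-alkylation (MOM ether formation) of the acidic vinylogous acid with a hard electrophile goes mainly to O4, and any O2-alkylated 4-pyranone isomer is removed by chromatography.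

Step 5
Reactants: 7 phloroglucinol
Product: 8 3,5-bis(methoxymethoxy)phenol
Conditions: MOMCl (2.0 equiv), i-Pr2NEt, DMF, 0 °C to rt; chromatography
Reagents that add atoms: chloromethyl methyl ether, COCCl
Why: Because of the threefold symmetry any two hydroxy groups give the same bis-ether (phenol O-alkylation), so only the degree of alkylation has to be set by stoichiometry, and the mono and tris ethers are separated off.

Step 6
Reactants: 8 3,5-bis(methoxymethoxy)phenol
Product: 9 [3,5-bis(methoxymethoxy)phenoxy]triisopropylsilane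
Conditions: TIPSCl, imidazole, DMF, rt
Reagents that add atoms: chlorotriisopropylsilane, CC(C)[Si](Cl)(C(C)C)C(C)C
Why: Standard phenol silylation marks the future O1 with a bulky group that survives n-BuLi and shields its two ortho positions from metalation.

Step 7
Reactants: 9 [3,5-bis(methoxymethoxy)phenoxy]triisopropylsilane; 6 6-ethyl-3-iodo-4-(methoxymethoxy)-5-methyl-2H-pyran-2-one
Product: 12 6-ethyl-3-[2,6-bis(methoxymethoxy)-4-(triisopropylsilyloxy)phenyl]-4-(methoxymethoxy)-5-methyl-2H-pyran-2-one, via aryllithium 10 (not isolated), via arylzinc chloride 11 (not isolated)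
Conditions: n-BuLi, THF, 0 °C; ZnCl2, 0 °C to rt; then 6, Pd2(dba)3 (2.5 mol %), RuPhos (10 mol %), THF, 65 °C
Reagents that add atoms: none
Why: Directed ortho-metalation takes place at the carbon flanked by both MOM ethers, and transmetalation to zinc followed by Negishi coupling with a bulky dialkylbiarylphosphine, a catalyst type proven for fourfold ortho-substituted biaryls, joins it to the readily inserting C3–I bond without the protodeboronation that plagues 2,6-dialkoxyarylboron reagents.

Step 8
Reactants: 12 6-ethyl-3-[2,6-bis(methoxymethoxy)-4-(triisopropylsilyloxy)phenyl]-4-(methoxymethoxy)-5-methyl-2H-pyran-2-one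
Product: 13 6-ethyl-3-[4-hydroxy-2,6-bis(methoxymethoxy)phenyl]-4-(methoxymethoxy)-5-methyl-2H-pyran-2-one
Conditions: Bu4NF, AcOH (1:1), THF, 0 °C to rt
Reagents that add atoms: none
Why: Fluoride cleaves the aryl silyl ether selectively, and the acetic acid buffer keeps basic fluoride and phenoxide away from the pyranone acetal.

Step 9
Reactants: 13 6-ethyl-3-[4-hydroxy-2,6-bis(methoxymethoxy)phenyl]-4-(methoxymethoxy)-5-methyl-2H-pyran-2-one; 14 2-methylbut-3-yn-2-ol
Product: 16 6-ethyl-3-[2,6-bis(methoxymethoxy)-4-(2-methylbut-3-yn-2-yloxy)phenyl]-4-(methoxymethoxy)-5-methyl-2H-pyran-2-one, via 2-methylbut-3-yn-2-yl trifluoroacetate 15 (not isolated)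
Conditions: 14, (CF3CO)2O, DBU, MeCN, −5 °C; then 13, DBU, CuCl2 (1 mol %), MeCN, −5 °C
Reagents that add atoms: none
Why: Copper-catalysed O-propargylation of a phenol with a tertiary propargylic ester, the standard entry to aryl 1,1-dimethylpropargyl ethers, suits 13 because both positions ortho to its phenol are still open.

Step 10
Reactants: 16 6-ethyl-3-[2,6-bis(methoxymethoxy)-4-(2-methylbut-3-yn-2-yloxy)phenyl]-4-(methoxymethoxy)-5-methyl-2H-pyran-2-one
Product: 17 6-ethyl-3-[2,6-bis(methoxymethoxy)-4-(2-methylbut-3-en-2-yloxy)phenyl]-4-(methoxymethoxy)-5-methyl-2H-pyran-2-one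
Conditions: H2 (1 atm), Pd/CaCO3–Pb(OAc)2 (Lindlar catalyst), quinoline, EtOAc, rt
Reagents that add atoms: none
Why: Lindlar semihydrogenation stops the terminal alkyne at the vinyl stage, and it is placed before the iodination so that no C–I bond meets palladium and hydrogen.

Step 11
Reactants: 17 6-ethyl-3-[2,6-bis(methoxymethoxy)-4-(2-methylbut-3-en-2-yloxy)phenyl]-4-(methoxymethoxy)-5-methyl-2H-pyran-2-one
Product: 18 6-ethyl-3-[3-iodo-2,6-bis(methoxymethoxy)-4-(2-methylbut-3-en-2-yloxy)phenyl]-4-(methoxymethoxy)-5-methyl-2H-pyran-2-one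
Conditions: NIS (1.0 equiv), MeCN, −20 to 0 °C, dark; Na2S2O3 quench
Reagents that add atoms: N-iodosuccinimide, O=C1CCC(=O)N1I
Why: In this electrophilic aromatic iodination of a trialkoxybenzene the two open ring positions are equivalent, the first iodine slows a second substitution, and the monosubstituted vinyl group is far less nucleophilic than the arene, which is why iodine enters before the electron-rich prenyl olefin exists.

Step 12
Reactants: 18 6-ethyl-3-[3-iodo-2,6-bis(methoxymethoxy)-4-(2-methylbut-3-en-2-yloxy)phenyl]-4-(methoxymethoxy)-5-methyl-2H-pyran-2-one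
Product: 20 6-ethyl-3-[4-hydroxy-3-iodo-2,6-bis(methoxymethoxy)-5-(3-methylbut-2-en-1-yl)phenyl]-4-(methoxymethoxy)-5-methyl-2H-pyran-2-one, via ortho-dienone 19 (not isolated)
Conditions: PhNEt2, 120 °C
Reagents that add atoms: none
Why: In the aromatic Claisen rearrangement the [3,3] shift turns the 1,1-dimethylallyl unit into a prenyl group on the only ortho carbon that bears hydrogen, dienone 19 rearomatises to the phenol, and a shift to the iodinated ortho carbon is reversible and unproductive.

Step 13
Reactants: 20 6-ethyl-3-[4-hydroxy-3-iodo-2,6-bis(methoxymethoxy)-5-(3-methylbut-2-en-1-yl)phenyl]-4-(methoxymethoxy)-5-methyl-2H-pyran-2-one; 21 carbon monoxide; 22 phenylacetylene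
Product: 25 6-[6-ethyl-4-(methoxymethoxy)-5-methyl-2-oxo-2H-pyran-3-yl]-5,7-bis(methoxymethoxy)-8-(3-methylbut-2-en-1-yl)-2-phenyl-4H-chromen-4-one, via ortho-hydroxyaryl ynone 23 (not isolated), via beta-diethylamino enone 24 (not isolated)
Conditions: PdCl2(PPh3)2 (5 mol %), CO (10 bar), Et2NH (5 equiv), DMF, 70 °C
Reagents that add atoms: none
Why: PdCl2(PPh3)2 is reduced in the flask to zerovalent palladium, which inserts into the C4a–I bond of 20, CO insertion gives the aroylpalladium iodide, and copper-free coupling with the amine-deprotonated alkyne releases ynone 23, the closest known reaction type being the carbonylative Sonogashira annulation of 2-iodophenols and terminal alkynes to chromones. Et2NH then adds to the beta carbon (C2) of 23 to give enaminone 24, and the phenol on C8a displaces the amine by addition–elimination. Ring C thus closes in the 6-endo sense (6-endo-dig counted from the ynone, 6-endo-trig at the enaminone stage), and the 5-exo path to the aurone is shut off because the amine has already polarised and occupied C2. No stereocentre is formed. The step needs CO insertion to outrun direct alkynylation, which the CO pressure and the absence of a copper salt favour, and it needs closure through the right oxygen, which is certain because O5 and O7 are MOM ethers, iodine sits on C4a alone and the prenyl group already occupies C8. The pyranone is fully substituted and flanked by the twisted ring A, so the hindered amine, kept to a few equivalents, should leave it and its acetal untouched.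

Step 14
Reactants: 25 6-[6-ethyl-4-(methoxymethoxy)-5-methyl-2-oxo-2H-pyran-3-yl]-5,7-bis(methoxymethoxy)-8-(3-methylbut-2-en-1-yl)-2-phenyl-4H-chromen-4-one
Product: 26 (2S)-6-[6-ethyl-4-(methoxymethoxy)-5-methyl-2-oxo-2H-pyran-3-yl]-5,7-bis(methoxymethoxy)-8-(3-methylbut-2-en-1-yl)-2-phenylchroman-4-one
Conditions: Cu(OAc)2 (5 mol %), (S)-DTBM-SEGPHOS (5.5 mol %), (EtO)2MeSiH, t-BuOH, toluene, 0 °C to rt
Reagents that add atoms: none
Why: In this copper hydride asymmetric conjugate reduction, a reaction type established for chromones, the bisphosphine-bound CuH delivers hydride to one face of C2 and t-BuOH protonates the copper enolate before it can expel the C8a phenoxide, so the (S) centre is set by the ligand alone (its antipode to be confirmed on flavone itself and exchanged if required), while the prenyl olefin and the tetrasubstituted pyranone are inert to CuH.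

Step 15
Reactants: 26 (2S)-6-[6-ethyl-4-(methoxymethoxy)-5-methyl-2-oxo-2H-pyran-3-yl]-5,7-bis(methoxymethoxy)-8-(3-methylbut-2-en-1-yl)-2-phenylchroman-4-one
Product: 27 (2S)-6-(6-ethyl-4-hydroxy-5-methyl-2-oxo-2H-pyran-3-yl)-5,7-dihydroxy-8-(3-methylbut-2-en-1-yl)-2-phenylchroman-4-one
Conditions: 3 M aq HCl, MeOH, 40 °C
Reagents that add atoms: none
Why: Acid-catalysed transacetalisation removes all three MOM groups as dimethoxymethane, and dilute acid at 40 °C is chosen because flavanones lose C2 integrity through base-induced ring opening and not under mild acid, and because stronger acid would start chroman formation between the prenyl group and O7 or dehydrative furan closure between the pyranone O4 and a ring A phenol.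

Compound list
1 | 3-pentanone | CCC(=O)CC | starting material
2 | (Z)-3-(trimethylsilyloxy)pent-2-ene | C/C=C(/CC)O[Si](C)(C)C | intermediate
3 | malonyl dichloride | O=C(Cl)CC(=O)Cl | starting material
4 | 6-ethyl-4-hydroxy-5-methyl-2H-pyran-2-one | CCc1oc(=O)cc(O)c1C | intermediate
5 | 6-ethyl-4-hydroxy-3-iodo-5-methyl-2H-pyran-2-one | CCc1oc(=O)c(I)c(O)c1C | intermediate
6 | 6-ethyl-3-iodo-4-(methoxymethoxy)-5-methyl-2H-pyran-2-one | CCc1oc(=O)c(I)c(OCOC)c1C | intermediate
7 | phloroglucinol | Oc1cc(O)cc(O)c1 | starting material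
8 | 3,5-bis(methoxymethoxy)phenol | COCOc1cc(O)cc(OCOC)c1 | intermediate
9 | [3,5-bis(methoxymethoxy)phenoxy]triisopropylsilane | COCOc1cc(OCOC)cc(O[Si](C(C)C)(C(C)C)C(C)C)c1 | intermediate
10 | 2,6-bis(methoxymethoxy)-4-(triisopropylsilyloxy)phenyllithium (not isolated) | [Li]c1c(OCOC)cc(O[Si](C(C)C)(C(C)C)C(C)C)cc1OCOC | intermediate
11 | 2,6-bis(methoxymethoxy)-4-(triisopropylsilyloxy)phenylzinc chloride (not isolated) | Cl[Zn]c1c(OCOC)cc(O[Si](C(C)C)(C(C)C)C(C)C)cc1OCOC | intermediate
12 | 6-ethyl-3-[2,6-bis(methoxymethoxy)-4-(triisopropylsilyloxy)phenyl]-4-(methoxymethoxy)-5-methyl-2H-pyran-2-one | CCc1oc(=O)c(-c2c(OCOC)cc(O[Si](C(C)C)(C(C)C)C(C)C)cc2OCOC)c(OCOC)c1C | intermediate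
13 | 6-ethyl-3-[4-hydroxy-2,6-bis(methoxymethoxy)phenyl]-4-(methoxymethoxy)-5-methyl-2H-pyran-2-one | CCc1oc(=O)c(-c2c(OCOC)cc(O)cc2OCOC)c(OCOC)c1C | intermediate
14 | 2-methylbut-3-yn-2-ol | CC(C)(O)C#C | starting material
15 | 2-methylbut-3-yn-2-yl trifluoroacetate (not isolated) | C#CC(C)(C)OC(=O)C(F)(F)F | intermediate
16 | 6-ethyl-3-[2,6-bis(methoxymethoxy)-4-(2-methylbut-3-yn-2-yloxy)phenyl]-4-(methoxymethoxy)-5-methyl-2H-pyran-2-one | CCc1oc(=O)c(-c2c(OCOC)cc(OC(C)(C)C#C)cc2OCOC)c(OCOC)c1C | intermediate
17 | 6-ethyl-3-[2,6-bis(methoxymethoxy)-4-(2-methylbut-3-en-2-yloxy)phenyl]-4-(methoxymethoxy)-5-methyl-2H-pyran-2-one | CCc1oc(=O)c(-c2c(OCOC)cc(OC(C)(C)C=C)cc2OCOC)c(OCOC)c1C | intermediate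
18 | 6-ethyl-3-[3-iodo-2,6-bis(methoxymethoxy)-4-(2-methylbut-3-en-2-yloxy)phenyl]-4-(methoxymethoxy)-5-methyl-2H-pyran-2-one | CCc1oc(=O)c(-c2c(OCOC)cc(OC(C)(C)C=C)c(I)c2OCOC)c(OCOC)c1C | intermediate
19 | racemic 2-iodo-3,5-bis(methoxymethoxy)-6-prenylcyclohexa-2,4-dien-1-one bearing the protected pyranone at C4 (Claisen dienone, not isolated) | CCc1oc(=O)c(C2=C(OCOC)C(CC=C(C)C)C(=O)C(I)=C2OCOC)c(OCOC)c1C | intermediate
20 | 6-ethyl-3-[4-hydroxy-3-iodo-2,6-bis(methoxymethoxy)-5-(3-methylbut-2-en-1-yl)phenyl]-4-(methoxymethoxy)-5-methyl-2H-pyran-2-one | CCc1oc(=O)c(-c2c(OCOC)c(I)c(O)c(CC=C(C)C)c2OCOC)c(OCOC)c1C | intermediate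
21 | carbon monoxide | [C-]#[O+] | starting material
22 | phenylacetylene | C#Cc1ccccc1 | starting material
23 | 6-ethyl-3-[4-hydroxy-2,6-bis(methoxymethoxy)-3-(3-phenylprop-2-ynoyl)-5-prenylphenyl]-4-(methoxymethoxy)-5-methyl-2H-pyran-2-one (not isolated) | CCc1oc(=O)c(-c2c(OCOC)c(C(=O)C#Cc3ccccc3)c(O)c(CC=C(C)C)c2OCOC)c(OCOC)c1C | intermediate
24 | 3-[3-(3-diethylamino-3-phenylprop-2-enoyl)-4-hydroxy-2,6-bis(methoxymethoxy)-5-prenylphenyl]-6-ethyl-4-(methoxymethoxy)-5-methyl-2H-pyran-2-one, olefin geometry immaterial (not isolated) | CCc1oc(=O)c(-c2c(OCOC)c(C(=O)C=C(N(CC)CC)c3ccccc3)c(O)c(CC=C(C)C)c2OCOC)c(OCOC)c1C | intermediate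
25 | 6-[6-ethyl-4-(methoxymethoxy)-5-methyl-2-oxo-2H-pyran-3-yl]-5,7-bis(methoxymethoxy)-8-(3-methylbut-2-en-1-yl)-2-phenyl-4H-chromen-4-one | CCc1oc(=O)c(-c2c(OCOC)c(CC=C(C)C)c3oc(-c4ccccc4)cc(=O)c3c2OCOC)c(OCOC)c1C | intermediate
26 | (2S)-6-[6-ethyl-4-(methoxymethoxy)-5-methyl-2-oxo-2H-pyran-3-yl]-5,7-bis(methoxymethoxy)-8-(3-methylbut-2-en-1-yl)-2-phenylchroman-4-one | CCc1oc(=O)c(-c2c(OCOC)c(CC=C(C)C)c3c(c2OCOC)C(=O)C[C@@H](c2ccccc2)O3)c(OCOC)c1C | intermediate
27 | (2S)-6-(6-ethyl-4-hydroxy-5-methyl-2-oxo-2H-pyran-3-yl)-5,7-dihydroxy-8-(3-methylbut-2-en-1-yl)-2-phenylchroman-4-one | CCc1oc(=O)c(-c2c(O)c(CC=C(C)C)c3c(c2O)C(=O)C[C@@H](c2ccccc2)O3)c(O)c1C | target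

Total step count: 15.
Longest linear sequence: 13 steps (steps 1–4 and 7–15, from 3-pentanone). The ring A branch from phloroglucinol runs through 11 steps (steps 5–15).

Steps most likely to fail

Step 13. CO insertion at the doubly ortho-flanked arylpalladium may be slow. Direct alkynylation followed by five-membered ring closure, capture of the aroylpalladium by the amine, or amine attack on the pyranone acetal could then overtake the annulation. The fallback brings in C4 together with the alkyne as an aldehyde carbon and uses no palladium. It sets out from 20. Deprotonation with MeMgCl and iodine–magnesium exchange with i-PrMgCl·LiCl (THF, −20 °C) should give the magnesiated chloromagnesium phenolate F1. Addition of F1 to 3-phenylprop-2-ynal gives the racemic propargylic alcohol F2. MnO2 (CH2Cl2, rt) oxidises F2 to ynone 23, now isolated. Et2NH in MeCN at rt to 40 °C carries 23 through 24 to 25, where the route is rejoined.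

Step 14. Facial selectivity on the crowded, electron-rich flavone may be poor, or the copper enolate may open ring C by expelling the phenoxide, with erosion of enantiopurity. The fallback replaces asymmetric induction by resolution and sets out from 25. Conjugate reduction with an achiral copper hydride (Cu(OAc)2, 1,2-bis(diphenylphosphino)benzene, (EtO)2MeSiH, t-BuOH, toluene) gives the racemic flavanone F3. Kinetic resolution follows by asymmetric transfer hydrogenation (Cp*RhCl[(R,R)-TsDPEN], HCO2H–Et3N, EtOAc, rt), stopped near half conversion. It reduces the (2R) ketone to the cis-(2R,4R)-flavan-4-ol F4 and leaves the (2S) ketone. That ketone is separated by chromatography and is 26, where the route is rejoined.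

Step 7. Transmetalation and reductive elimination at the fourfold ortho-substituted axis may be sluggish, so that protodemetalation of the arylzinc and reduction of the C3–I bond win. The fallback forms the same bond by ligand coupling on lead (Pinhey arylation), which tolerates crowded aryl groups. It sets out from aryllithium 10 (made from 9 as in step 7) and from pyranone 4. B(OMe)3 (−78 °C to rt, NH4Cl work-up) gives the arylboronic acid F5. Boron–lead exchange with Pb(OAc)4 and catalytic Hg(OAc)2 (CHCl3, 40 °C) gives the aryllead triacetate F6. Addition of 4 and pyridine (CHCl3, 40–60 °C) gives the 3-aryl-4-hydroxypyranone F7. MOMCl and i-Pr2NEt convert F7 into 12, where the route is rejoined. Steps 3 and 4 are then not needed.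

Further compounds
F1 | step 13 | chloromagnesium phenolate of 20 with MgCl in place of iodine | CCc1oc(=O)c(-c2c(OCOC)c([Mg]Cl)c(O[Mg]Cl)c(CC=C(C)C)c2OCOC)c(OCOC)c1C
F2 | step 13 | racemic 6-ethyl-3-[4-hydroxy-3-(1-hydroxy-3-phenylprop-2-yn-1-yl)-2,6-bis(methoxymethoxy)-5-prenylphenyl]-4-(methoxymethoxy)-5-methyl-2H-pyran-2-one | CCc1oc(=O)c(-c2c(OCOC)c(C(O)C#Cc3ccccc3)c(O)c(CC=C(C)C)c2OCOC)c(OCOC)c1C
F3 | step 14 | racemic 6-[6-ethyl-4-(methoxymethoxy)-5-methyl-2-oxo-2H-pyran-3-yl]-5,7-bis(methoxymethoxy)-8-prenyl-2-phenylchroman-4-one | CCc1oc(=O)c(-c2c(OCOC)c(CC=C(C)C)c3c(c2OCOC)C(=O)CC(c2ccccc2)O3)c(OCOC)c1C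
F4 | step 14 | (2R,4R)-6-[6-ethyl-4-(methoxymethoxy)-5-methyl-2-oxo-2H-pyran-3-yl]-5,7-bis(methoxymethoxy)-8-prenyl-2-phenylchroman-4-ol | CCc1oc(=O)c(-c2c(OCOC)c(CC=C(C)C)c3c(c2OCOC)[C@H](O)C[C@H](c2ccccc2)O3)c(OCOC)c1C
F5 | step 7 | [2,6-bis(methoxymethoxy)-4-(triisopropylsilyloxy)phenyl]boronic acid | OB(O)c1c(OCOC)cc(O[Si](C(C)C)(C(C)C)C(C)C)cc1OCOC
F6 | step 7 | [2,6-bis(methoxymethoxy)-4-(triisopropylsilyloxy)phenyl]lead triacetate | CC(=O)O[Pb](OC(C)=O)(OC(C)=O)c1c(OCOC)cc(O[Si](C(C)C)(C(C)C)C(C)C)cc1OCOC
F7 | step 7 | 6-ethyl-4-hydroxy-3-[2,6-bis(methoxymethoxy)-4-(triisopropylsilyloxy)phenyl]-5-methyl-2H-pyran-2-one | CCc1oc(=O)c(-c2c(OCOC)cc(O[Si](C(C)C)(C(C)C)C(C)C)cc2OCOC)c(O)c1C
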